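Cutting the C1–C2 bond of the cyclohexene ring is the basis of the route: C1 is the fully substituted carbinol carbon carrying CH2OBz, C2 the allylic carbinol carbon. With C2 at the ketone level this pair is an α-ketol, the product of a benzoin reaction. The ring is therefore closed by a carbene-catalysed crossed benzoin cyclisation in which the aldehyde carbon of a (Z)-enal, made nucleophilic, attacks a benzoyloxymethyl ketone. One operation forms the carbocycle and the quaternary C1 with its benzoate in place; C2 is set last by Luche reduction. The precursor is an open-chain keto-(Z)-enal on the acetonide of L-tartaric acid, which supplies C5 and C6.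

Key step: step 7

Remark: the ring carbons of the target are numbered C1 (C(OH)CH2OBz), C2 (CHOH), C3=C4, C5 and C6 (the two CHOAc); these labels are used for the corresponding atoms of all intermediates.

Step 1
Reactants: 1 dimethyl (4R,5R)-2,2-dimethyl-1,3-dioxolane-4,5-dicarboxylate
Product: 2 (4R,5R)-5-(methoxycarbonyl)-2,2-dimethyl-1,3-dioxolane-4-carboxylic acid
Conditions: KOH (1.0 equiv), MeOH, 0 °C to rt; aq. HCl to pH 2–3 on work-up
Reagents that add atoms: potassium hydroxide, [K+].[OH-]
Why: Ester saponification with one equivalent of hydroxide should stop at the mono-acid because the first carboxylate deactivates the molecule electrostatically and its potassium salt separates from methanol, and neither stereocentre is touched.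

Step 2
Reactants: 2 (4R,5R)-5-(methoxycarbonyl)-2,2-dimethyl-1,3-dioxolane-4-carboxylic acid
Product: 4 methyl (4R,5R)-5-formyl-2,2-dimethyl-1,3-dioxolane-4-carboxylate, via acid chloride 3 (not isolated)
Conditions: (COCl)2, DMF (cat.), CH2Cl2, 0 °C to rt; evaporate; LiAlH(OtBu)3 (1.0 equiv), THF, −78 °C
Reagents that add atoms: none
Why: Acid chloride formation followed by reduction with the hindered hydride LiAlH(OtBu)3 (acyl chloride to aldehyde) is much faster at −78 °C than attack on the methyl ester or on the aldehyde formed, and without base the α-alkoxy stereocentre should not epimerise.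

Step 3
Reactants: 4 methyl (4R,5R)-5-formyl-2,2-dimethyl-1,3-dioxolane-4-carboxylate
Product: 5 methyl (4R,5S)-5-[(Z)-2-(1,3-dioxolan-2-yl)ethenyl]-2,2-dimethyl-1,3-dioxolane-4-carboxylate
Conditions: (1,3-dioxolan-2-ylmethyl)triphenylphosphonium bromide, KN(SiMe3)2 (1.0 equiv to the salt), THF, −78 to 0 °C; then 4, −78 °C to rt
Reagents that add atoms: (1,3-dioxolan-2-ylmethyl)triphenylphosphonium bromide, [Br-].C1COC(C[P+](c2ccccc2)(c2ccccc2)c2ccccc2)O1
Why: Wittig olefination with the non-stabilised dioxolanylmethyl ylide under lithium-free conditions is kinetically (Z)-selective, the more so with an α-alkoxy aldehyde, and delivers C3 and C2 as a masked (Z)-enal while the ester is inert to the ylide at low temperature.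

Step 4
Reactants: 5 methyl (4R,5S)-5-[(Z)-2-(1,3-dioxolan-2-yl)ethenyl]-2,2-dimethyl-1,3-dioxolane-4-carboxylate
Product: 7 2-chloro-1-[(4R,5S)-5-[(Z)-2-(1,3-dioxolan-2-yl)ethenyl]-2,2-dimethyl-1,3-dioxolan-4-yl]ethan-1-one, via lithium hemiketal alkoxide 6 (not isolated)
Conditions: ICH2Cl (1.5 equiv), MeLi·LiBr (1.5 equiv, slow addition), THF/Et2O, −78 °C; aq. NH4Cl quench at −78 °C
Reagents that add atoms: chloroiodomethane, ClCI
Why: Ester homologation with a lithium carbenoid: chloromethyllithium, formed in situ by iodine–lithium exchange, should add only once because the α-alkoxy-chelated tetrahedral alkoxide 6 survives at −78 °C and collapses to the chloromethyl ketone only on quenching, and the Barbier mode leaves no free base to enolise C6.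

Step 5
Reactants: 7 2-chloro-1-[(4R,5S)-5-[(Z)-2-(1,3-dioxolan-2-yl)ethenyl]-2,2-dimethyl-1,3-dioxolan-4-yl]ethan-1-one
Product: 8 2-[(4R,5S)-5-[(Z)-2-(1,3-dioxolan-2-yl)ethenyl]-2,2-dimethyl-1,3-dioxolan-4-yl]-2-oxoethyl benzoate
Conditions: PhCO2Cs (1.2 equiv), DMF, rt
Reagents that add atoms: cesium benzoate, [Cs+].[O-]C(=O)c1ccccc1
Why: SN2 displacement of the strongly activated α-keto chloride by the weakly basic carboxylate installs the final benzoate directly and is too mild to enolise the ketone or to open the acetals.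

Step 6
Reactants: 8 2-[(4R,5S)-5-[(Z)-2-(1,3-dioxolan-2-yl)ethenyl]-2,2-dimethyl-1,3-dioxolan-4-yl]-2-oxoethyl benzoate
Product: 9 2-[(4R,5S)-2,2-dimethyl-5-[(Z)-3-oxoprop-1-enyl]-1,3-dioxolan-4-yl]-2-oxoethyl benzoate
Conditions: TsOH·H2O (10 mol %), acetone/H2O (20:1), 0 °C, short contact; NaHCO3 quench; used at once
Reagents that add atoms: water, O
Why: Acid-catalysed acetal hydrolysis should be selective for the 2-alkenyl-1,3-dioxolane, which ionises through an allyl-stabilised oxocarbenium ion, while acetone as solvent holds the isopropylidene acetal in place by mass action and low temperature with short contact preserves the (Z)-geometry.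

Step 7
Reactants: 9 2-[(4R,5S)-2,2-dimethyl-5-[(Z)-3-oxoprop-1-enyl]-1,3-dioxolan-4-yl]-2-oxoethyl benzoate
Product: 11 [(3aR,4R,7aS)-4-hydroxy-2,2-dimethyl-5-oxo-3a,4,5,7a-tetrahydro-1,3-benzodioxol-4-yl]methyl benzoate, via Breslow intermediate 10 (not isolated)
Conditions: 2-(pentafluorophenyl)-6,7-dihydro-5H-pyrrolo[2,1-c][1,2,4]triazol-2-ium tetrafluoroborate (20 mol %), iPr2NEt (20 mol %), toluene (0.05 M), rt
Reagents that add atoms: none
Why: Proposed new method: the triazolylidene adds to the enal carbonyl and proton transfer gives Breslow intermediate 10, whose C2 carbon (now an acyl-anion equivalent) attacks the C1 ketone, after which proton transfer and loss of the carbene release the α-ketol; the closest known reaction type is the carbene-catalysed intramolecular crossed aldehyde–ketone benzoin cyclisation, established for aryl and alkyl aldehydes including sugar-derived keto-aldehydes but not for a (Z)-enal as donor. The carbocycle closes in the 6-exo-trig mode at the ketone carbonyl. The new stereocentre C1 (4R in 11) is under substrate control: the trans-fused dioxolane fixes a half-chair in which the CH2OBz arm takes the equatorial site, so that C2 adds to the Si face of the ketone and the new hydroxyl ends up axial, cis to the C6 oxygen. The step needs acyl-anion rather than homoenolate reactivity, which the two-atom spacer secures because attack through C4 could only close a four-membered ring, helped by the electron-poor N-C6F5 triazolium and a weak amine base that should not trigger β-elimination at the α-oxygenated ketone. Scrambling of the alkene geometry in 10 through its homoenolate form would be harmless, since the two forms interconvert and only the (Z)-form can cyclise.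

Step 8
Reactants: 11 [(3aR,4R,7aS)-4-hydroxy-2,2-dimethyl-5-oxo-3a,4,5,7a-tetrahydro-1,3-benzodioxol-4-yl]methyl benzoate
Product: 12 [(1R,5S,6R)-1,5,6-trihydroxy-2-oxocyclohex-3-en-1-yl]methyl benzoate
Conditions: TFA/H2O (4:1), 0 °C; co-evaporate with toluene
Reagents that add atoms: none
Why: Acetal hydrolysis: the isopropylidene acetal is trans-fused to the cyclohexene and therefore strained, so aqueous acid should cleave it quickly under conditions that leave the benzoate, the enone and all stereocentres untouched.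

Step 9
Reactants: 12 [(1R,5S,6R)-1,5,6-trihydroxy-2-oxocyclohex-3-en-1-yl]methyl benzoate
Product: 13 [(1R,5S,6R)-5,6-bis(acetyloxy)-1-hydroxy-2-oxocyclohex-3-en-1-yl]methyl benzoate
Conditions: Ac2O (2.5 equiv), pyridine, CH2Cl2, 0 °C
Reagents that add atoms: acetic anhydride, CC(=O)OC(C)=O
Why: Acylation with acetic anhydride and pyridine should esterify the two secondary hydroxyls at C5 and C6 but not the hindered tertiary α-ketol hydroxyl at C1 (no DMAP), and because C2 is still a ketone no protecting group is needed to tell the future C2 hydroxyl apart.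

Step 10
Reactants: 13 [(1R,5S,6R)-5,6-bis(acetyloxy)-1-hydroxy-2-oxocyclohex-3-en-1-yl]methyl benzoate
Product: 14 [(1S,2S,5S,6R)-5,6-bis(acetyloxy)-1,2-dihydroxycyclohex-3-en-1-yl]methyl benzoate
Conditions: NaBH4, CeCl3·7H2O, MeOH, −78 °C
Reagents that add atoms: none
Why: Luche 1,2-reduction: in the half-chair with both acetoxy groups and the CH2OBz arm equatorial the C1 hydroxyl is axial, so hydride should add axially to the Re face of the C2 carbonyl, anti to that C–O bond (Felkin–Anh), giving the (2S) alcohol cis to the C1 hydroxyl without touching the esters.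

Compound list
1 | dimethyl (4R,5R)-2,2-dimethyl-1,3-dioxolane-4,5-dicarboxylate (dimethyl 2,3-O-isopropylidene-L-tartrate) | COC(=O)[C@@H]1OC(C)(C)O[C@H]1C(=O)OC | starting material
2 | (4R,5R)-5-(methoxycarbonyl)-2,2-dimethyl-1,3-dioxolane-4-carboxylic acid | OC(=O)[C@@H]1OC(C)(C)O[C@H]1C(=O)OC | intermediate
3 | methyl (4R,5R)-5-(chlorocarbonyl)-2,2-dimethyl-1,3-dioxolane-4-carboxylate (acid chloride, not isolated) | ClC(=O)[C@@H]1OC(C)(C)O[C@H]1C(=O)OC | intermediate
4 | methyl (4R,5R)-5-formyl-2,2-dimethyl-1,3-dioxolane-4-carboxylate | O=C[C@@H]1OC(C)(C)O[C@H]1C(=O)OC | intermediate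
5 | methyl (4R,5S)-5-[(Z)-2-(1,3-dioxolan-2-yl)ethenyl]-2,2-dimethyl-1,3-dioxolane-4-carboxylate | C1(OCCO1)/C=C\[C@@H]2OC(C)(C)O[C@H]2C(=O)OC | intermediate
6 | lithium hemiketal alkoxide formed from 5 and chloromethyllithium (not isolated; hemiketal carbon of undefined configuration) | C1(OCCO1)/C=C\[C@@H]2OC(C)(C)O[C@H]2C([O-])(OC)CCl.[Li+] | intermediate
7 | 2-chloro-1-[(4R,5S)-5-[(Z)-2-(1,3-dioxolan-2-yl)ethenyl]-2,2-dimethyl-1,3-dioxolan-4-yl]ethan-1-one | C1(OCCO1)/C=C\[C@@H]2OC(C)(C)O[C@H]2C(=O)CCl | intermediate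
8 | 2-[(4R,5S)-5-[(Z)-2-(1,3-dioxolan-2-yl)ethenyl]-2,2-dimethyl-1,3-dioxolan-4-yl]-2-oxoethyl benzoate | C1(OCCO1)/C=C\[C@@H]2OC(C)(C)O[C@H]2C(=O)COC(=O)c3ccccc3 | intermediate
9 | 2-[(4R,5S)-2,2-dimethyl-5-[(Z)-3-oxoprop-1-enyl]-1,3-dioxolan-4-yl]-2-oxoethyl benzoate | O=C/C=C\[C@@H]1OC(C)(C)O[C@H]1C(=O)COC(=O)c1ccccc1 | intermediate
10 | Breslow intermediate: enaminol adduct of the triazolylidene at the aldehyde carbon of 9 (not isolated; enaminol geometry undefined) | OC(=C1N(c2c(F)c(F)c(F)c(F)c2F)N=C2CCCN12)/C=C\[C@@H]1OC(C)(C)O[C@H]1C(=O)COC(=O)c1ccccc1 | intermediate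
11 | [(3aR,4R,7aS)-4-hydroxy-2,2-dimethyl-5-oxo-3a,4,5,7a-tetrahydro-1,3-benzodioxol-4-yl]methyl benzoate | O=C1C=C[C@@H]2OC(C)(C)O[C@H]2[C@]1(O)COC(=O)c1ccccc1 | intermediate
12 | [(1R,5S,6R)-1,5,6-trihydroxy-2-oxocyclohex-3-en-1-yl]methyl benzoate | O=C1C=C[C@H](O)[C@@H](O)[C@]1(O)COC(=O)c1ccccc1 | intermediate
13 | [(1R,5S,6R)-5,6-bis(acetyloxy)-1-hydroxy-2-oxocyclohex-3-en-1-yl]methyl benzoate | O=C1C=C[C@H](OC(C)=O)[C@@H](OC(C)=O)[C@]1(O)COC(=O)c1ccccc1 | intermediate
14 | [(1S,2S,5S,6R)-5,6-bis(acetyloxy)-1,2-dihydroxycyclohex-3-en-1-yl]methyl benzoate | CC(=O)O[C@H]1C=C[C@H](O)[C@@](O)(COC(=O)c2ccccc2)[C@@H]1OC(C)=O | target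

Total step count: 10. Longest linear sequence: 10 steps (fully linear from 1).

Steps most likely to fail

Step 7. The Breslow intermediate may be diverted into the homoenolate manifold (β-protonation and redox consumption of the aldehyde), or the amine base may trigger β-elimination at the oxygenated ketone before ring closure. The fallback uses known chemistry, sets out from 8 and comes back at 11. Hydrogenation of the alkene (H2, RhCl(PPh3)3, benzene/EtOH) should give the saturated acetal 2-[(4R,5S)-5-[2-(1,3-dioxolan-2-yl)ethyl]-2,2-dimethyl-1,3-dioxolan-4-yl]-2-oxoethyl benzoate F1. Acetal hydrolysis as in step 6 should give the saturated keto aldehyde 2-[(4R,5S)-2,2-dimethyl-5-(3-oxopropyl)-1,3-dioxolan-4-yl]-2-oxoethyl benzoate F2. The established carbene-catalysed alkyl aldehyde–ketone benzoin cyclisation (same triazolium salt and base) should give the saturated α-ketol [(3aR,4R,7aS)-4-hydroxy-2,2-dimethyl-5-oxohexahydro-1,3-benzodioxol-4-yl]methyl benzoate F3. IBX dehydrogenation (DMSO, 70 °C), which can only involve the single enolisable α-carbon C3, should then give enone 11.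

Step 6. The acid needed to unmask the aldehyde may isomerise the (Z)-enal to the (E)-enal, which cannot cyclise directly, or may strip the isopropylidene acetal. The fallback avoids any acid-labile aldehyde mask, sets out from 4 and comes back at 9. Stork–Zhao olefination ((iodomethyl)triphenylphosphonium iodide, NaN(SiMe3)2, THF/DMPU, −78 °C) should give the (Z)-vinyl iodide methyl (4R,5S)-5-[(Z)-2-iodoethenyl]-2,2-dimethyl-1,3-dioxolane-4-carboxylate F4. The conditions of steps 4 and 5 should then give the chloromethyl ketone 2-chloro-1-[(4R,5S)-5-[(Z)-2-iodoethenyl]-2,2-dimethyl-1,3-dioxolan-4-yl]ethan-1-one F5 and the benzoate 2-[(4R,5S)-5-[(Z)-2-iodoethenyl]-2,2-dimethyl-1,3-dioxolan-4-yl]-2-oxoethyl benzoate F6. Pd(PPh3)4-catalysed reductive carbonylation (CO 1 atm, Bu3SnH added slowly, toluene, 50 °C) should convert the vinyl iodide into enal 9 under neutral conditions with retention of geometry.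

Step 10. Facial selectivity of hydride delivery may be poor in the conformationally mobile diacetate 13, giving the trans-1,2-diol as well. The fallback reduces while the ring is still locked, sets out from 11 and comes back at 14. Luche reduction of 11, whose trans-fused dioxolane holds the C1 hydroxyl axial, should give the cis-diol [(3aR,4S,5S,7aS)-4,5-dihydroxy-2,2-dimethyl-3a,4,5,7a-tetrahydro-1,3-benzodioxol-4-yl]methyl benzoate F7. 2,2-Dimethoxypropane with PPTS in acetone should protect that diol as a second, cis-fused isopropylidene acetal, the bis-acetonide F8. 60% aqueous AcOH at rt should cleave only the strained trans-fused acetal, giving the C5,C6-diol that keeps the C1,C2-acetonide F9. Ac2O/pyridine/DMAP should give its C5,C6-diacetate F10, and TFA/H2O (9:1, 0 °C) should release 14.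

Further compounds
F1 | step 7 | 2-[(4R,5S)-5-[2-(1,3-dioxolan-2-yl)ethyl]-2,2-dimethyl-1,3-dioxolan-4-yl]-2-oxoethyl benzoate | C1(OCCO1)CC[C@@H]2OC(C)(C)O[C@H]2C(=O)COC(=O)c3ccccc3
F2 | step 7 | 2-[(4R,5S)-2,2-dimethyl-5-(3-oxopropyl)-1,3-dioxolan-4-yl]-2-oxoethyl benzoate | O=CCC[C@@H]1OC(C)(C)O[C@H]1C(=O)COC(=O)c1ccccc1
F3 | step 7 | [(3aR,4R,7aS)-4-hydroxy-2,2-dimethyl-5-oxohexahydro-1,3-benzodioxol-4-yl]methyl benzoate | O=C1CC[C@@H]2OC(C)(C)O[C@H]2[C@]1(O)COC(=O)c1ccccc1
F4 | step 6 | methyl (4R,5S)-5-[(Z)-2-iodoethenyl]-2,2-dimethyl-1,3-dioxolane-4-carboxylate | I/C=C\[C@@H]1OC(C)(C)O[C@H]1C(=O)OC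
F5 | step 6 | 2-chloro-1-[(4R,5S)-5-[(Z)-2-iodoethenyl]-2,2-dimethyl-1,3-dioxolan-4-yl]ethan-1-one | I/C=C\[C@@H]1OC(C)(C)O[C@H]1C(=O)CCl
F6 | step 6 | 2-[(4R,5S)-5-[(Z)-2-iodoethenyl]-2,2-dimethyl-1,3-dioxolan-4-yl]-2-oxoethyl benzoate | I/C=C\[C@@H]1OC(C)(C)O[C@H]1C(=O)COC(=O)c1ccccc1
F7 | step 10 | [(3aR,4S,5S,7aS)-4,5-dihydroxy-2,2-dimethyl-3a,4,5,7a-tetrahydro-1,3-benzodioxol-4-yl]methyl benzoate | O[C@H]1C=C[C@@H]2OC(C)(C)O[C@H]2[C@]1(O)COC(=O)c1ccccc1
F8 | step 10 | bis-acetonide of F7 (second isopropylidene acetal cis-fused across the C1 and C2 oxygens) | CC1(C)O[C@H]2C=C[C@@H]3OC(C)(C)O[C@H]3[C@@]2(COC(=O)c4ccccc4)O1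
F9 | step 10 | C5,C6-diol retaining the C1,C2-isopropylidene acetal | CC1(C)O[C@H]2C=C[C@H](O)[C@@H](O)[C@@]2(COC(=O)c3ccccc3)O1
F10 | step 10 | C5,C6-diacetate retaining the C1,C2-isopropylidene acetal | CC1(C)O[C@H]2C=C[C@H](OC(C)=O)[C@@H](OC(C)=O)[C@@]2(COC(=O)c3ccccc3)O1
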